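The earlier runs and the new flask come from a simulation from invented constants; noise was put on by code.

In a one-step world each partner makes one single product and the flask stops, like a tank filling with no outlet. Here the readings also show double product, which takes two partners.

all flasks: starting material 0.20 M
- theta: partner 0.29 equiv; capture agent 0.010 M; run made earlier
- delta: partner 1.4 equiv; capture agent 0.010 M; run made earlier
- Monday's: partner 0.500 equiv; capture agent 0.0100 M; time 50 min
- Saturday's: partner 1.00 equiv; capture agent 0.0100 M; time 50 min
- Tuesday's: partner 2.00 equiv; capture agent 0.0100 M; time 50 min

| run | time / min | single product / % | double product / % |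
|---|---|---|---|
| theta | 2.00 | 10.7 | 0 |
| theta | 6.00 | 18.5 | 0.8 |
| theta | 12.0 | 20.4 | 0.7 |
| theta | 20.0 | 20.4 | 0.8 |
| theta | 25.0 | 20.2 | 0.5 |
| delta | 2.00 | 37.4 | 5.3 |
| delta | 4.00 | 46.0 | 10.4 |
| delta | 8.00 | 48.2 | 14.8 |
| delta | 12.0 | 47.4 | 15.4 |
| delta | 25.0 | 42.8 | 13.0 |

(standard deviation of a reading: 0.3 percentage points)
- amount of single product at the end, in percent of the starting material charged, for each flask in turn (Monday's, Saturday's, Tuesday's)
- the earlier runs were read with a standard deviation of 0.3 percentage points

The reckoning here takes the capture agent as a fast step that costs one partner per capture agent. Theta's readings at 20.0 min, counting two partners per double product, leave 7.00 % of the starting material's worth of partner unaccounted for, against a capture agent charge of 5.00 %.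

Monday's flask then holds 45.0 % of free partner: partner charged less capture agent charged, in percent of the starting material charged. Saturday's holds 95.0 % and Tuesday's 195 %.

One extreme has single product never reacting further, so it ends at the free partner, capped at 95.0 %. The other has the second addition instantaneous, so single product ends at zero. Delta read 48.2 % of single product beside 14.8 % of double product at 8.00 min, so the new flasks are put between the two extremes. The readings put single product at 85.0 % of free partner in theta and, at its highest reading, at 35.7 % in delta. A straight line between these readings puts Monday's near 34.1 % and Saturday's near 50.8 %, with partner the limiting reagent in Monday's, whose free partner is less than the cap. Tuesday's free partner exceeds the 190 % needed to take all uncaptured starting material to double product, so its single product is put below delta's last reading of 42.8 %.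

The forecast gives 28 %, 36 % and 29 %, on the suggestion that “a by-product of partner decay attacks the products”. For Saturday's it stands lower than the reckoning here.

The flasks give 34.0 %, 48.3 % and 12.1 %.

    starting material + partner → single product (k = 0.0220 M⁻¹ s⁻¹)
    partner + single product → double product (k = 0.0100 M⁻¹ s⁻¹)
    single product + capture agent → trapped intermediate (k = 0.0600 M⁻¹ s⁻¹)
    double product ⇌ isomer of the product (K = 3.10, k = 0.00250 s⁻¹)

On Monday's flask, single product plus two partners for each double product and each isomer of the product comes to 45.0 %, against 45.0 % of free partner. With 0.0060 % of the partner charge left in Monday's flask at 50.0 min, the half-life of starting material by the first step is 1500 h, far longer than the 50 min of the run. On Tuesday's flask the same count, with the remaining partner added, comes to 195 %, against 195 %. In Tuesday's flask 8.8 % of the partner charge still stands at 50.0 min, and single product has fallen from 22.4 % at 25.0 min to 12.1 %.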